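3 questions stand on this flask, and I reckon them from two numbers read from Tuesday's run.

* how much of the substrate has reacted by 40 min
* how much target there is at 40 min, in percent of the substrate charged
* how much isomer of the product there is at 40 min, in percent of the substrate charged

| flask | substrate | partner | remark | time |
|---|---|---|---|---|
| Tuesday's | 3 M (in portions, 2) | 1 M | run made earlier; portions every 15 s |  |
| flask | 2.0 M (in portions, 2) | 1.00 M | the portions of substrate follow each other after 15 s, the first at the start | 40 min |

Tuesday's run (percent of the substrate charged)

| time / min | substrate / % | target / % | isomer of the product / % |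
|---|---|---|---|
| 0.333 | 76.3 | 17.4 | 6.0 |
| 0.500 | 75.5 | 16.0 | 7.7 |
| 0.667 | 74.8 | 14.8 | 10.2 |
| 1.00 | 74.0 | 12.3 | 13.7 |
| 1.50 | 72.3 | 10.5 | 17.5 |
| 2.50 | 71.2 | 7.7 | 20.1 |
| 4.00 | 70.5 | 6.6 | 22.3 |

(scatter of a reading: 0.3 percentage points)



Tuesday's flask and this flask look nearly the same: 2 portions of substrate 15 s apart, and partner as the limiting reagent. They differ in the substrate charge, 3 M against 2.0 M. Tuesday's shares add to about 100 percent, so you may count one substrate in each product; that each also holds one partner is my assumption.

Take the even split of the products, ratio 1, as the zero of the scale. Tuesday's isomer over target reads 0.345 at 0.333 min, below that zero, and 3.38 at 4.00 min, above it. The target comes first and the isomer overtakes it: kinetic against thermodynamic control.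

At 4.00 min Tuesday's products hold 0.867 M, leaving 0.133 M of partner beside 2.11 M of substrate, so

K = 3.08 L mol⁻¹

is the closing constant, both products over free substrate times free partner. It is a rough reading: the partner left comes out as a difference, and Tuesday's isomer still rose 2.2 percentage points over the last interval.

My reckoning counts this flask as at equilibrium, since 40 min is ten times Tuesday's last reading. With x the products, S and B the charges:

x = K(S − x)(B − x), so x = 0.789 M

With the same K, my reckoning puts less product in this flask than Tuesday's last reading shows but a larger share of its charge: conversion 39.5%. Tuesday's last split then gives target 9.01% and isomer 30.4%.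

The forecast, reasoning that “the flask is fully equilibrated, so the dosing doesn't matter”, stands higher on conversion than my reckoning: 40.6%, target 8.6%, isomer 32%.

This flask gives 40.1% conversion, 9.35% target and 30.8% isomer of the product.

    substrate + partner ⇌ target (K = 0.790 L mol⁻¹, k = 0.160 L mol⁻¹ s⁻¹)
    substrate + partner ⇌ isomer of the product (K = 2.60 L mol⁻¹, k = 0.0140 L mol⁻¹ s⁻¹)

Over the second half of this flask's time the largest change of any share is 0 points, and the portions leave the conversion unchanged. Now carry K and the split to the neighbour charged with 2.5 M of partner. The same root gives 1.51 M of products, so conversion 75.5% and isomer 58.3%. That neighbour stands at 76.6% conversion with 58.8% isomer of the product.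

Readings and results come from a simulation on assumed constants, and the scatter is random.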